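## The problem

The target is a C15 tricycle built around a cyclobutane (C2, C3, C8, C7) that is bridged across both diagonals. C3 and C7 are joined by the enone unit C4(=O)–C5=C6(CH3), giving a bicyclo[3.1.1]heptenone. C2 and C8 are joined by the chain C1–C11–C10–C9, giving a bicyclo[4.1.1]octane, and the two bridges lie on opposite faces of the four-membered ring. There are seven stereocentres, two of them quaternary (C1 with the C12 methyl and the C13 oxymethylene, C8 with the C15 methyl). The seven-membered bridge carries a 1,3-anti pair of oxygens at C9 and C11, each next to a quaternary carbon. The ring-fusion centres C3, C7 and C8 can be set together in one cycloaddition and can then govern C2; C1 must be set in the same bond-forming event that attaches it to C2; C11 can direct C9 by intramolecular hydride delivery. Three hydroxyls carry two kinds of ester (acetate at C11, angelates at C9 and C13), so the 1,3-diol must be differentiated without acyl migration, and the angelates, which isomerise to tiglates under base, nucleophilic catalysis or heat, have to come last. The strained cyclobutane is best made late and under neutral conditions. The feature that allows this is that the C2–C3 bond joins two methine carbons, C3 being alpha to the C4 ketone: replacing that bond by NH gives a pyrrolidine (N, C2, C7, C8, C3) inside a strain-free cis-fused bicyclo[5.4.0]undecenone with both C–N bonds on one face, so deleting nitrogen can only re-form the bond with the required configurations.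

## Retrosynthesis

**Ester bonds.** The two angelate C–O bonds of 33 are cut first, giving diol 30 and angelic acid 31; 30 comes from silyl ether 29. The acetate is not cut here, because it is installed earlier by a reaction that distinguishes C11 from C9. Placing the angelates last keeps them away from every basic or radical step; the forward reaction only has to acylate a primary and a hindered secondary alcohol without Z to E isomerisation.

**C2–C3 (key cut).** In 29 the C2–C3 bond is replaced by a bridging NH, giving amine 27. The neighbouring cyclobutane bonds (C2–C7, C3–C8) would call for a [2+2] next to quaternary C8 with the seven-membered bridge as tether; C2–C3 is the only ring bond between two CH carbons, one of them able to stabilise a radical. Amine 27 holds all seven stereocentres but no four-membered ring. The forward step must N-aminate a hindered amine and close the 1,4-biradical faster than it fragments.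

**C10–C11 and the C9/C11 oxygens.** Amine 27 is the deprotected form of carbamate 26. The anti 1,3-diol monoacetate of 26 is traced to β-hydroxy ketone 25 (Evans–Tishchenko reduction with acetaldehyde), and 25 to keto aldehyde 24 by an aldol cut of C10–C11. This cut is preferred to C1–C2 or C8–C9, which would break at quaternary carbons, and to a metathesis closure, which would need a later hydration. In 24 the only enolisable position is the C10 methyl and the aldehyde has no α-hydrogen. The forward pair of steps must set C11 on the face opposite the nitrogen bridge and then deliver hydride to C9 from that same face.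

**C4 oxygen and the C11 aldehyde.** The aldehyde of 24 comes from the vinyl group of enone 22, and the C4 carbonyl of 22 from the C4=C5 alkene of 20 by a singlet-oxygen ene reaction with transposition. Doing the ene step after the pyrrolidine exists makes C3 a bridgehead, so only C6–H can be abstracted. Doing it before the vinyl cleavage turns the ring alkene into an electron-poor enone that the cleavage reagent leaves alone.

**N–C2.** Carbamate 20 is the protected form of amine 19, which comes from diketone 16 by carbamate removal and intramolecular reductive amination. N–C2 is cut in preference to N–C3 because N–C3 is set in the cycloaddition, while C2 is the carbonyl carbon that served to attach C1. The forward reduction must deliver hydride to the face of the bridged imine turned away from the C8 acetyl group, so that the C1 substituent ends up on the side from which the seven-membered ring can close.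

**C1–C2.** Diketone 16 comes from alcohol 15, and 15 from aldehyde 10 and the γ,γ-disubstituted allylboronic acid 14. This creates quaternary C1 together with a (disposable) C2 carbinol through a closed transition state; the vinyl group is the latent C11 aldehyde. Enolate alkylations at C1 would give no comparable control. Reagent 14 comes from allylic alcohol 13, ester 12 and silyloxyacetone 11.

**C3–C8, C6–C7 and C9–C10.** Aldehyde 10 comes from lactone acetal 9 by addition of a methyl nucleophile to C9, and 9 from a Diels–Alder reaction of dienyl carbamate 4 with butenolide 8. The polarity is matched: the nitrogen-bearing diene terminus C3 bonds to the α-carbon C8 and C6 to C7. One step sets C3, C7 and C8, brings in the nitrogen, and leaves C2 at the aldehyde level and C9 at the acid level, cis to each other. The menthyloxy acetal carbon of 8 fixes the absolute configuration and is then discarded. Annulation onto a cycloheptanedione was set aside because it leaves C9 and C11 unoxygenated and C8 to be quaternised against the polarity of the enone.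

**Building blocks.** Butenolide 8 comes from hydroxybutenolide 6 and (−)-menthol 7, and 6 from 3-methylfuran-2-carboxylic acid 5. Diene 4 comes from sorbic acid 1 by Curtius rearrangement.

## Roads not taken

Alternative 1: The cut is C1–C2 and C8–C9. In the forward step a Lewis acid opens the central bond of the acyl bicyclobutane A2 and the 1-benzyloxy-3-silyloxy diene A3 adds across it, giving the bicyclo[4.1.1]octene A1 with the cyclobutane already present. This is the most convergent road: the four-membered ring never has to be made, and the seven-membered ring appears in one step. Its weak points are the supply of A2 as a single enantiomer (a strained tricycle), the unproven regiochemistry and C1/C9 configuration of a stepwise cationic addition, and what A1 still lacks: C13 is missing, so C1 must be quaternised next to the cyclobutane; C15 is an ester that must become a methyl group; C4 is unoxidised; C11 must be reduced with control. In convergence this road is better than the chosen plan. The chosen plan sets against it that both quaternary carbons, all seven stereocentres and the full oxygen pattern are in place, each through a reaction with a clear stereochemical model, before its single uncertain step.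

Alternative 2: The cut is C2–C7 and C3–C8. Dehydrochlorination of the dienoyl chloride A5 gives the vinylketene A6, whose ketene adds across the remote trisubstituted alkene to give the bicyclo[3.1.1]heptanone A4. Intramolecular ketene–alkene cycloaddition is a well-tried route to this ring system, so the cyclobutane is formed with more certainty than by a nitrogen deletion, and quaternary C8 and the six-membered ring come from an acyclic precursor with one stereocentre. The weakness is the rest of the molecule: A4 has C2 as a hindered cyclobutanone and only a one-carbon stub at C8. The whole C1–C11–C10–C9 bridge would have to be built across the strained ring, C1 added to the cyclobutanone, the resulting tertiary alcohol removed with control at C2, and C1, C9 and C11 set on a medium ring. The enone would need cleavage of the exocyclic methylene and a desaturation. The chosen plan accepts a riskier ring-forming step in exchange for building the seven-membered ring on an unstrained scaffold.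

Alternative 3: The cut removes C10. The 4-6-6 tricyclic ketone A8 is homologated with a silylated diazomethane under Lewis acid, the less substituted carbon C9 migrating, to give the cycloheptanone A7. The migration preference is well understood and the chemistry before it is six-membered-ring chemistry. However, A8 already contains the doubly bridged cyclobutane, so the central difficulty is moved rather than solved. A7 also has no oxygen at C9 or C4: C9 would need desaturation and stereocontrolled oxygenation on the strained skeleton, C4 an allylic oxidation, and C11 a face-selective reduction. Its key step is at least as reliable as the chosen one, but it leaves more, and harder, work afterwards.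

Key step: step 17

Remark on the chemistry: locants C1–C15 of the target are kept for all intermediates; α is the face of the six-membered ring that carries nitrogen at C3 and β the other. The acetal epimer of 8 that crystallises is assumed to be 5R as in the unmethylated series; if it proves to be 5S, (+)-menthol is used.

Step 1
Reactants: 1 sorbic acid
Product: 4 tert-butyl N-[(1E,3E)-penta-1,3-dien-1-yl]carbamate, via sorboyl azide 2 (not isolated), via dienyl isocyanate 3 (not isolated)
Conditions: (PhO)2P(O)N3, Et3N, toluene, 0 °C to rt; 85 °C; then t-BuOH, 4-tert-butylcatechol (cat.), 85 °C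
Reagents that add atoms: diphenylphosphoryl azide, [N-]=[N+]=NP(=O)(Oc1ccccc1)Oc1ccccc1; tert-butanol, CC(C)(C)O
Why: Curtius rearrangement of the dienoyl azide keeps the E,E geometry, and trapping the isocyanate with tert-butanol gives the 1-(acylamino)diene whose nitrogen makes C6 the nucleophilic terminus.

Step 2
Reactants: 5 3-methylfuran-2-carboxylic acid
Product: 6 5-hydroxy-3-methylfuran-2(5H)-one
Conditions: O2, rose bengal (cat.), visible light, MeOH, 0 °C
Reagents that add atoms: dioxygen, O=O
Why: Sensitised photooxygenation adds singlet oxygen across C2/C5 of the furan ([4+2]) and the endoperoxide loses CO2; the carboxyl-bearing carbon becomes the lactone carbonyl (future C9), the methyl sits on the α-carbon (future C8) and the hemiacetal carbon is the future C2.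

Step 3
Reactants: 6 5-hydroxy-3-methylfuran-2(5H)-one; 7 (−)-menthol
Product: 8 (5R)-3-methyl-5-[(1R,2S,5R)-menthyloxy]furan-2(5H)-one
Conditions: camphorsulfonic acid (cat.), toluene, reflux, water separator; crystallisation, mother liquor re-equilibrated
Reagents that add atoms: none
Why: Acid-catalysed acetalisation under thermodynamic control; the acetal carbon epimerises through the oxocarbenium ion, so material can be funnelled into the 5R diastereomer, whose alkoxy group later shields one face of the dienophile.

Step 4
Reactants: 8 (5R)-menthyloxy butenolide; 4 dienyl carbamate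
Product: 9 cis-fused cyclohexene lactone acetal (3α-NHBoc; C4=C5; 6α-methyl; lactone C8–C9(=O)–O–C2H(O-menthyl)–C7 on the α face; 8β-methyl; menthyloxy trans to C6)
Conditions: toluene, 2,6-di-tert-butyl-4-methylphenol (cat.), 110 °C, sealed tube
Reagents that add atoms: none
Why: Thermal Diels–Alder reaction: the nitrogen-bearing terminus C3 bonds to the α-carbon C8 and C6 to C7 (ortho rule for a 1-donor diene); the lactone carbonyl is endo, so N, the C6 methyl and both lactone bonds are cis and the C8 methyl is trans; the diene adds anti to the menthyloxy group, which fixes the absolute configuration of C3, C7 and C8.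

Step 5
Reactants: 9 lactone acetal
Product: 10 keto aldehyde (3α-NHBoc; 6α-methyl; 7α-CHO (C2); 8α-acetyl (C9, C10); 8β-methyl)
Conditions: MeLi (2.2 equiv), THF, −78 °C; AcOH then aq. NH4Cl, −78 °C to rt
Reagents that add atoms: methyllithium, [Li]C
Why: Addition of an organolithium to a lactone carbonyl: the first equivalent deprotonates the carbamate, the second adds at C9; collapse of the tetrahedral intermediate on work-up gives the methyl ketone and frees the C2 aldehyde from the acyloxy acetal with loss of menthol, the hindered ketone resisting a second addition at −78 °C.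

Step 6
Reactants: 11 1-[(tert-butyldimethylsilyl)oxy]propan-2-one
Product: 12 methyl (2Z)-4-[(tert-butyldimethylsilyl)oxy]-3-methylbut-2-enoate
Conditions: (CF3CH2O)2P(O)CH2CO2Me, KN(SiMe3)2, 18-crown-6, THF, −78 °C
Reagents that add atoms: methyl bis(2,2,2-trifluoroethyl)phosphonoacetate, COC(=O)CP(=O)(OCC(F)(F)F)OCC(F)(F)F
Why: Still–Gennari olefination; the electron-poor phosphonate under dissociating conditions gives the kinetic Z alkene, with the ester cis to the silyloxymethyl group.

Step 7
Reactants: 12 Z enoate
Product: 13 (2Z)-4-[(tert-butyldimethylsilyl)oxy]-3-methylbut-2-en-1-ol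
Conditions: i-Bu2AlH (2.2 equiv), CH2Cl2, −78 °C; aq. Rochelle salt
Reagents that add atoms: none
Why: 1,2-Reduction of the enoate at low temperature leaves the trisubstituted Z alkene untouched.

Step 8
Reactants: 13 Z allylic alcohol; 10 keto aldehyde
Product: 15 homoallylic alcohol (C2 carbinol; quaternary C1 with methyl; CH2OTBS and vinyl; C1 configured as in the target), via (Z)-allylboronic acid 14 (not isolated)
Conditions: [Pd(MeCN)4](BF4)2 (5 mol %), B2(OH)4, DMSO/MeOH, rt; extraction into degassed CHCl3; then 10, 4 Å molecular sieves, 0 °C to rt
Reagents that add atoms: none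
Why: Palladium-catalysed borylation of the allylic alcohol gives the linear allylboronic acid with retention of alkene geometry, which adds to the aldehyde (not the hindered ketone) through a closed chair transition state (Zimmerman–Traxler). With attack anti to quaternary C8 (Felkin–Anh) and the ring residue equatorial, the Z reagent places CH2OTBS axial and the methyl equatorial, which gives the C1 configuration of the target; the C2 configuration is irrelevant.

Step 9
Reactants: 15 homoallylic alcohol
Product: 16 diketone (C2 ketone; C9 methyl ketone; NHBoc; vinyl on C1)
Conditions: Dess–Martin periodinane, NaHCO3, CH2Cl2, 0 °C to rt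
Reagents that add atoms: none
Why: Dess–Martin oxidation of a hindered secondary alcohol under buffered conditions; the C2 centre is erased on purpose, C1 is quaternary and cannot epimerise, and C7 is not enolised.

Step 10
Reactants: 16 diketone
Product: 19 bridged pyrrolidine (secondary amine joining C2 and C3; C1 side chain on the face of the C8 acetyl group), via amino diketone 17 (not isolated), via bridged cyclic imine 18 (not isolated)
Conditions: Me3SiOTf, 2,6-lutidine, CH2Cl2, 0 °C; MeOH; concentrate; then AcOH, NaBH(OAc)3, ClCH2CH2Cl, rt
Reagents that add atoms: none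
Why: Silyl-triflate cleavage of the carbamate spares the silyl ether; the freed C3 amine condenses with the C2 ketone (five-membered ring, intramolecular reductive amination). Hydride is expected on the face away from the C8 acetyl group, which overhangs the other face as the syn bridge methyl does in camphor, so H enters anti and the C1 substituent ends up syn to C9.

Step 11
Reactants: 19 bridged pyrrolidine
Product: 20 N-Boc bridged pyrrolidine
Conditions: Boc2O, Et3N, DMAP (cat.), CH2Cl2, 40 °C
Reagents that add atoms: di-tert-butyl dicarbonate, CC(C)(C)OC(=O)OC(=O)OC(C)(C)C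
Why: Carbamoylation of the secondary amine; the carbamate keeps nitrogen inert towards singlet oxygen, acetic anhydride and OsO4 in the next steps.

Step 12
Reactants: 20 N-Boc bridged pyrrolidine
Product: 22 enone (C4 ketone; C5=C6), via allylic hydroperoxide 21 (not isolated)
Conditions: O2, tetraphenylporphyrin (cat.), visible light, CH2Cl2, 0 °C; then Ac2O, pyridine, DMAP (cat.), 0 °C to rt
Reagents that add atoms: dioxygen, O=O
Why: Schenck ene reaction from the β face, where the axial C6–H is the only abstractable allylic hydrogen (C3 is a bridgehead), puts oxygen on C4 and moves the alkene to C5=C6; acetylation of the secondary hydroperoxide and elimination (Kornblum–DeLaMare type) gives the enone in the same flask.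

Step 13
Reactants: 22 enone
Product: 24 keto aldehyde (C11 aldehyde on quaternary C1), via diol 23 (not isolated)
Conditions: OsO4 (2 mol %), NaIO4, 2,6-lutidine, dioxane/H2O 3:1, rt
Reagents that add atoms: sodium periodate (oxygen relayed by OsO4), [Na+].[O-]I(=O)(=O)=O
Why: Lemieux–Johnson cleavage; the monosubstituted vinyl group is dihydroxylated much faster than the electron-poor trisubstituted enone, and the aldehyde has no α-hydrogen.

Step 14
Reactants: 24 keto aldehyde
Product: 25 β-hydroxy ketone (seven-membered ring closed; C11–OH on the face opposite the nitrogen bridge and cis to the C12 methyl; C9 ketone)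
Conditions: LiN(SiMe3)2 (1.05 equiv), THF, −78 °C; AcOH quench at −78 °C
Reagents that add atoms: none
Why: Intramolecular aldol addition (7-enolexo-exo-trig): the C10 methyl is the only position that can be enolised, since C3 and C7 are bridgeheads and the aldehyde has no α-hydrogen. The hydroxyl is expected on the open face, anti to the silyloxymethyl group and away from the carbamate, which is also the less congested aldolate if the addition equilibrates.

Step 15
Reactants: 25 β-hydroxy ketone
Product: 26 anti diol monoacetate (C11 acetate; C9 hydroxyl on the nitrogen-bridge face)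
Conditions: CH3CHO (10 equiv), SmI2 (30 mol %), THF, −10 °C
Reagents that add atoms: acetaldehyde, CC=O
Why: Evans–Tishchenko reduction: the C11 alkoxide forms a hemiacetal with acetaldehyde and its hydride is delivered within a samarium-bound six-membered transition state to the C9 carbonyl on the same face, so C9–OH ends anti to C11–O; the hemiacetal carbon becomes the C11 acetate. The enone has no β-hydroxyl and is left alone.

Step 16
Reactants: 26 anti diol monoacetate
Product: 27 aza-bridged bicyclo[5.4.0]undecenone (NH joining C2 and C3; C11 acetate; C9 hydroxyl; C13 TBS ether)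
Conditions: Me3SiOTf, 2,6-lutidine, CH2Cl2, 0 °C; then MeOH, aq. citric acid
Reagents that add atoms: none
Why: Silyl-triflate cleavage of the tert-butyl carbamate spares the TBS ether and the acetate; the transient trimethylsilyl ether at C9 is hydrolysed on work-up.

Step 17
Reactants: 27 aza-bridged bicyclo[5.4.0]undecenone
Product: 29 tricyclic enone (cyclobutane C2–C3 formed; C11 acetate; C9 hydroxyl; C13 TBS ether), via isodiazene 28 (not isolated)
Conditions: N-(benzyloxy)-N-(pivaloyloxy)-4-(trifluoromethyl)benzamide (1.5 equiv), THF, 45 °C
Reagents that add atoms: none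
Why: The secondary amine attacks the nitrogen of the anomeric amide and displaces pivalate; the N-amino-N-alkoxy amide rearranges with loss of benzyl 4-(trifluoromethyl)benzoate to isodiazene 28, which extrudes N2 and leaves a singlet 1,4-biradical at C2 and C3. The closest known reaction type is the isodiazene-mediated nitrogen deletion of secondary amines, including the contraction of pyrrolidines to cyclobutanes and of bridged azabicycles to bridged carbocycles. The cyclobutane (C2, C3, C8, C7) closes by intramolecular radical–radical recombination, which also completes the bicyclo[3.1.1]heptenone and bicyclo[4.1.1]octane units. C2 and C3 are formed with retention because each radical centre stays held by its two ring bonds on the face from which nitrogen left, so the bond can only form there. Closure has to outrun β-scission of C7–C8, which would open both carbocycles to a strained eleven-membered trienone, and hydrogen transfer, for which the carbonyl-stabilised C3 radical has no well-placed β-hydrogen. Tautomerisation of 28 to a hydrazone is blocked because C3 is a bridgehead and a C2=N bond would be a strained bridgehead double bond. The amine is the only group nucleophilic enough for the reagent; the C9 hydroxyl, the esters and the silyl ether are inert under the neutral conditions.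

Step 18
Reactants: 29 tricyclic enone
Product: 30 diol (C9 and C13 hydroxyls free; C11 acetate)
Conditions: HF·pyridine, pyridine/THF, 0 °C to rt
Reagents that add atoms: none
Why: Fluoride cleavage of the primary silyl ether under buffered acidic conditions, which avoid acetate migration and leave the enone and cyclobutane untouched.

Step 19
Reactants: 30 diol; 31 angelic acid
Product: 33 CNP0364726.1 (C9 and C13 angelates; C11 acetate), via angelic mixed anhydride 32 (not isolated)
Conditions: 31 (4 equiv), 2,4,6-trichlorobenzoyl chloride, Et3N, toluene, rt; then 30, 80 °C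
Reagents that add atoms: none
Why: Yamaguchi esterification without a nucleophilic catalyst; the mixed anhydride acylates the primary C13 and the hindered C9 hydroxyl on heating, conditions under which the Z geometry of angelates is preserved.

**Compound list**

1 | (2E,4E)-hexa-2,4-dienoic acid (sorbic acid) | C/C=C/C=C/C(=O)O | starting material
2 | (2E,4E)-hexa-2,4-dienoyl azide | C/C=C/C=C/C(=O)N=[N+]=[N-] | intermediate
3 | (1E,3E)-1-isocyanatopenta-1,3-diene | C/C=C/C=C/N=C=O | intermediate
4 | tert-butyl N-[(1E,3E)-penta-1,3-dien-1-yl]carbamate | C/C=C/C=C/NC(=O)OC(C)(C)C | intermediate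
5 | 3-methylfuran-2-carboxylic acid | Cc1ccoc1C(=O)O | starting material
6 | 5-hydroxy-3-methylfuran-2(5H)-one (racemic) | CC1=CC(O)OC1=O | intermediate
7 | (1R,2S,5R)-(−)-menthol | CC(C)[C@@H]1CC[C@@H](C)C[C@H]1O | starting material
8 | (5R)-3-methyl-5-[(1R,2S,5R)-menthyloxy]furan-2(5H)-one | CC1=C[C@H](O[C@@H]2C[C@H](C)CC[C@H]2C(C)C)OC1=O | intermediate
9 | Diels–Alder adduct: cis-fused cyclohexene lactone acetal, 3α-NHBoc, 6α-methyl, 8β-methyl, menthyloxy on C2 | CC(C)(C)OC(=O)N[C@H]1C=C[C@@H](C)[C@H]2[C@H](O[C@@H]3C[C@H](C)CC[C@H]3C(C)C)OC(=O)[C@@]12C | intermediate
10 | keto aldehyde: 3α-NHBoc, 6α-methyl, 7α-formyl, 8α-acetyl, 8β-methyl cyclohex-4-ene | CC(C)(C)OC(=O)N[C@H]1C=C[C@@H](C)[C@@H](C=O)[C@@]1(C)C(C)=O | intermediate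
11 | 1-[(tert-butyldimethylsilyl)oxy]propan-2-one | CC(=O)CO[Si](C)(C)C(C)(C)C | starting material
12 | methyl (2Z)-4-[(tert-butyldimethylsilyl)oxy]-3-methylbut-2-enoate | COC(=O)/C=C(/C)CO[Si](C)(C)C(C)(C)C | intermediate
13 | (2Z)-4-[(tert-butyldimethylsilyl)oxy]-3-methylbut-2-en-1-ol | OC/C=C(/C)CO[Si](C)(C)C(C)(C)C | intermediate
14 | [(2Z)-4-[(tert-butyldimethylsilyl)oxy]-3-methylbut-2-en-1-yl]boronic acid | OB(O)C/C=C(/C)CO[Si](C)(C)C(C)(C)C | intermediate
15 | homoallylic alcohol: C2 carbinol, quaternary C1 (methyl, CH2OTBS, vinyl) | CC(C)(C)OC(=O)N[C@H]1C=C[C@@H](C)[C@@H]([C@H](O)[C@@](C)(CO[Si](C)(C)C(C)(C)C)C=C)[C@@]1(C)C(C)=O | intermediate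
16 | diketone: C2 ketone, C9 methyl ketone | CC(C)(C)OC(=O)N[C@H]1C=C[C@@H](C)[C@@H](C(=O)[C@@](C)(CO[Si](C)(C)C(C)(C)C)C=C)[C@@]1(C)C(C)=O | intermediate
17 | amino diketone (free C3 amine) | N[C@H]1C=C[C@@H](C)[C@@H](C(=O)[C@@](C)(CO[Si](C)(C)C(C)(C)C)C=C)[C@@]1(C)C(C)=O | intermediate
18 | bridged cyclic imine (N=C2) | C=C[C@](C)(CO[Si](C)(C)C(C)(C)C)C1=N[C@H]2C=C[C@@H](C)[C@@H]1[C@@]2(C)C(C)=O | intermediate
19 | bridged pyrrolidine, NH joining C2 and C3 | C=C[C@](C)(CO[Si](C)(C)C(C)(C)C)[C@@H]1N[C@H]2C=C[C@@H](C)[C@@H]1[C@@]2(C)C(C)=O | intermediate
20 | N-Boc bridged pyrrolidine | C=C[C@](C)(CO[Si](C)(C)C(C)(C)C)[C@@H]1N(C(=O)OC(C)(C)C)[C@H]2C=C[C@@H](C)[C@@H]1[C@@]2(C)C(C)=O | intermediate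
21 | allylic hydroperoxide (C4–OOH on the β face, C5=C6) | C=C[C@](C)(CO[Si](C)(C)C(C)(C)C)[C@@H]1N(C(=O)OC(C)(C)C)[C@H]2[C@H](OO)C=C(C)[C@@H]1[C@@]2(C)C(C)=O | intermediate
22 | enone (C4 ketone, C5=C6) | C=C[C@](C)(CO[Si](C)(C)C(C)(C)C)[C@@H]1N(C(=O)OC(C)(C)C)[C@H]2C(=O)C=C(C)[C@@H]1[C@@]2(C)C(C)=O | intermediate
23 | diol from the vinyl group (carbinol configuration not defined) | OCC(O)[C@](C)(CO[Si](C)(C)C(C)(C)C)[C@@H]1N(C(=O)OC(C)(C)C)[C@H]2C(=O)C=C(C)[C@@H]1[C@@]2(C)C(C)=O | intermediate
24 | keto aldehyde (C11 aldehyde, C9 methyl ketone) | O=C[C@](C)(CO[Si](C)(C)C(C)(C)C)[C@@H]1N(C(=O)OC(C)(C)C)[C@H]2C(=O)C=C(C)[C@@H]1[C@@]2(C)C(C)=O | intermediate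
25 | β-hydroxy ketone, seven-membered ring closed (C11–OH, C9 ketone) | CC(C)(C)[Si](C)(C)OC[C@]1(C)[C@@H]2N(C(=O)OC(C)(C)C)[C@H]3C(=O)C=C(C)[C@@H]2[C@@]3(C)C(=O)C[C@H]1O | intermediate
26 | anti diol monoacetate (C11 acetate, C9 hydroxyl), N-Boc | CC(C)(C)[Si](C)(C)OC[C@]1(C)[C@@H]2N(C(=O)OC(C)(C)C)[C@H]3C(=O)C=C(C)[C@@H]2[C@@]3(C)[C@H](O)C[C@H]1OC(C)=O | intermediate
27 | aza-bridged bicyclo[5.4.0]undecenone, NH joining C2 and C3 | CC(C)(C)[Si](C)(C)OC[C@]1(C)[C@@H]2N[C@H]3C(=O)C=C(C)[C@@H]2[C@@]3(C)[C@H](O)C[C@H]1OC(C)=O | intermediate
28 | isodiazene of 27 | CC(C)(C)[Si](C)(C)OC[C@]1(C)[C@@H]2[N+](=[N-])[C@H]3C(=O)C=C(C)[C@@H]2[C@@]3(C)[C@H](O)C[C@H]1OC(C)=O | intermediate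
29 | tricyclic enone with the cyclobutane (C11 acetate, C9 hydroxyl, C13 TBS ether) | CC(C)(C)[Si](C)(C)OC[C@]1(C)[C@@H]2[C@H]3C(=O)C=C(C)[C@@H]2[C@@]3(C)[C@H](O)C[C@H]1OC(C)=O | intermediate
30 | tricyclic diol (C9 and C13 hydroxyls, C11 acetate) | OC[C@]1(C)[C@@H]2[C@H]3C(=O)C=C(C)[C@@H]2[C@@]3(C)[C@H](O)C[C@H]1OC(C)=O | intermediate
31 | angelic acid, (2Z)-2-methylbut-2-enoic acid | C/C=C(/C)C(=O)O | starting material
32 | angelic 2,4,6-trichlorobenzoic anhydride | C/C=C(/C)C(=O)OC(=O)c1c(Cl)cc(Cl)cc1Cl | intermediate
33 | CNP0364726.1 | C/C=C(/C)C(=O)OC[C@]1(C)[C@@H]2[C@H]3C(=O)C=C(C)[C@@H]2[C@@]3(C)[C@H](OC(=O)/C(C)=C\C)C[C@H]1OC(C)=O | target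

**Step count and risks**

Total: 19 steps. Longest linear sequence: 16 steps (steps 2–5 and 8–19, from 5).

Step 17 (key step). The most likely failures are sluggish N-amination of the hindered, weakly basic α-amino ketone nitrogen, and, once the isodiazene forms, fragmentation or hydrogen transfer competing with closure to the strained ring. Fallback: from 27, nitrogen is aminated with hydroxylamine-O-sulfonic acid and K2CO3 to the isolable N-amino pyrrolidine F1, and F1 is oxidised with PhI(OAc)2 in CH2Cl2 at 0 °C. This reaches the isodiazene by a separate N–N bond-forming step and at low temperature, where cage recombination is favoured, and returns to the route at 29.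

Step 4. The α-methyl butenolide is a weak dienophile, so thermal decomposition of the dienyl carbamate may compete, and the α-methyl group may erode endo selectivity. Fallback: from 4, the diene is combined with citraconic anhydride at room temperature, where the same regiochemistry and endo addition are expected from a much more reactive partner, giving the racemic anhydride adduct F2. LiAlH(Ot-Bu)3 in THF at −78 °C reduces the less hindered C2 carbonyl to the racemic hydroxy lactone F3. Acid-catalysed acetalisation with 7 gives 9 together with the diastereomeric acetal F4 of the other enantiomer; the two are separated, and the route is rejoined at 9.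

Step 8. Facial selectivity on the aldehyde may be low or reversed, or the Z geometry of the boron reagent may be partly lost; either would scramble C1. Fallback: from 14 and 10, the boronic acid is esterified with pinacol to the pinacol boronate F5, which is configurationally robust and unreactive on its own. Its addition to 10 is run with a chiral BINOL-derived phosphoric acid, so the face of the aldehyde is set by the catalyst and not by the substrate; the closed transition state still translates the Z geometry into C1. The route is rejoined at 15.

Step 10. Hydride delivery to the bridged imine may occur on the wrong face, which would put the C1 side chain where the seven-membered ring cannot close. Fallback: the order of bond formation is reversed so that the carbon group, not hydride, enters on that face. From 10, the carbamate is cleaved as in step 10 and the amine closes onto the aldehyde to the bridged cyclic aldimine F6. The E reagent is made from 11 by olefination with triethyl phosphonoacetate to the E enoate F7, reduction to the E allylic alcohol F8 and borylation to the (E)-allylboronic acid F9. Addition of F9 to F6 through the same closed transition state (the ring-locked imine behaves like an aldehyde, and the E geometry is the one that gives the target C1 when carbon enters on this face) returns to the route at 19.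

Step 14. The aldol may show poor facial selectivity at C11, or retro-aldol and dehydration may intervene. Fallback: from 24, the ring closure is run under equilibrating basic conditions (NaOMe, MeOH) through to the cycloheptenone F10. Copper-catalysed conjugate borylation (CuCl, NaOt-Bu, bisphosphine, B2pin2, MeOH) from the open face, anti to the silyloxymethyl group and the nitrogen bridge, gives the β-boryl ketone F11, and oxidation with NaBO3 with retention rejoins the route at 25.

**Further compounds**

F1 | step 17 | N-amino derivative of 27 (1,1-disubstituted hydrazine) | CC(C)(C)[Si](C)(C)OC[C@]1(C)[C@@H]2N(N)[C@H]3C(=O)C=C(C)[C@@H]2[C@@]3(C)[C@H](O)C[C@H]1OC(C)=O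
F2 | step 4 | racemic citraconic anhydride adduct of 4 (enantiomer leading to 9 drawn) | CC(C)(C)OC(=O)N[C@H]1C=C[C@@H](C)[C@H]2C(=O)OC(=O)[C@@]12C
F3 | step 4 | racemic hydroxy lactone, C2 reduced (enantiomer leading to 9 drawn, lactol carbon undefined) | CC(C)(C)OC(=O)N[C@H]1C=C[C@@H](C)[C@H]2C(O)OC(=O)[C@@]12C
F4 | step 4 | diastereomeric menthyl acetal of the enantiomeric core | CC(C)(C)OC(=O)N[C@@H]1C=C[C@H](C)[C@@H]2[C@@H](O[C@@H]3C[C@H](C)CC[C@H]3C(C)C)OC(=O)[C@]12C
F5 | step 8 | pinacol [(2Z)-4-[(tert-butyldimethylsilyl)oxy]-3-methylbut-2-en-1-yl]boronate | CC1(C)OB(C/C=C(/C)CO[Si](C)(C)C(C)(C)C)OC1(C)C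
F6 | step 10 | bridged cyclic aldimine from 10 | C1=N[C@H]2C=C[C@@H](C)[C@@H]1[C@@]2(C)C(C)=O
F7 | step 10 | ethyl (2E)-4-[(tert-butyldimethylsilyl)oxy]-3-methylbut-2-enoate | CCOC(=O)/C=C(\C)CO[Si](C)(C)C(C)(C)C
F8 | step 10 | (2E)-4-[(tert-butyldimethylsilyl)oxy]-3-methylbut-2-en-1-ol | OC/C=C(\C)CO[Si](C)(C)C(C)(C)C
F9 | step 10 | [(2E)-4-[(tert-butyldimethylsilyl)oxy]-3-methylbut-2-en-1-yl]boronic acid | OB(O)C/C=C(\C)CO[Si](C)(C)C(C)(C)C
F10 | step 14 | cycloheptenone (C9 ketone, C10=C11) | CC(C)(C)[Si](C)(C)OC[C@]1(C)[C@@H]2N(C(=O)OC(C)(C)C)[C@H]3C(=O)C=C(C)[C@@H]2[C@@]3(C)C(=O)C=C1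
F11 | step 14 | β-boryl ketone (pinacolboryl on C11) | CC(C)(C)[Si](C)(C)OC[C@]1(C)[C@@H]2N(C(=O)OC(C)(C)C)[C@H]3C(=O)C=C(C)[C@@H]2[C@@]3(C)C(=O)C[C@H]1B1OC(C)(C)C(C)(C)O1
A1 | alternative 1 | tricyclic silyl enol ether with C9 benzyl ether and C8 ester | C[C@H]1[C@@H]2[C@H]3CC=C(C)[C@@H]2[C@@]3(C(=O)OC)[C@H](OCc4ccccc4)C=C1O[Si](C)(C)C(C)(C)C
A2 | alternative 1 | methyl 3-methyltricyclo[4.1.0.0(2,7)]hept-3-ene-1-carboxylate (acyl bicyclobutane) | COC(=O)[C@]12[C@@H]3CC=C(C)[C@H]1[C@H]23
A3 | alternative 1 | (1E,3Z)-1-(benzyloxy)-3-[(tert-butyldimethylsilyl)oxy]penta-1,3-diene | C/C=C(\O[Si](C)(C)C(C)(C)C)/C=C/OCc1ccccc1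
A4 | alternative 2 | 7-(silyloxymethyl)-4,7-dimethyl-2-methylenebicyclo[3.1.1]heptan-6-one | C=C1C[C@@H](C)[C@H]2C(=O)[C@@H]1[C@]2(C)CO[Si](C)(C)C(C)(C)C
A5 | alternative 2 | (2E,6E)-8-[(tert-butyldimethylsilyl)oxy]-3,5,7-trimethylocta-2,6-dienoyl chloride | O=C(Cl)/C=C(\C)C[C@@H](C)/C=C(\C)CO[Si](C)(C)C(C)(C)C
A6 | alternative 2 | vinylketene from A5 | O=C=CC(=C)C[C@@H](C)/C=C(\C)CO[Si](C)(C)C(C)(C)C
A7 | alternative 3 | ring-expanded tricyclic cycloheptanone | CC(C)(C)[Si](C)(C)OC[C@]1(C)[C@@H]2[C@H]3CC=C(C)[C@@H]2[C@@]3(C)CCC1=O
A8 | alternative 3 | 4-6-6 tricyclic ketone | CC(C)(C)[Si](C)(C)OC[C@]1(C)[C@@H]2[C@H]3CC=C(C)[C@@H]2[C@@]3(C)CC1=O
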